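## Retrosynthetic overview

1. Ester C–O bond: target 18 ⇒ diol 10 + (2Z)-2-methyl-3-(methylsulfanyl)prop-2-enoic acid 16 (Yamaguchi esterification, last step).
2. Side chain on ring B: 10 ⇒ dienone alcohol 7 + acetone (selenolate Michael addition, aldol, selenoxide elimination).
3. Key C–C bond, between the methyl-bearing CH and the quaternary ring-fusion carbon: 7 ⇒ phenol 4. Oxidation turns the para carbon of the phenol into an electrophile (phenoxonium, a vinylogous enolonium), which is attacked by the tethered E olefin. Both carbons are natural nucleophiles. Acetate capture gives the C–O bond, and a lipase selects the enantiomer.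
4. 4 ⇒ 3-bromo-4-methylphenol + (E)-piperylene (hydroboration, B-alkyl Suzuki). 16 ⇒ propargyl alcohol (anti-carbomagnesiation/iodination, oxidation, C–S coupling).
5. Ring order: ring B is bought as the benzene ring; ring A is closed in the dearomatising step 2.

Assumption: the bicycle is numbered as a naphthalene throughout, and racemic acetate 6 is written with the SMILES of the enantiomer that is carried forward.

## Route

Step 1
Reactants: 1 3-bromo-4-methylphenol; 2 (3E)-penta-1,3-diene
Product: 4 4-methyl-3-[(3E)-pent-3-en-1-yl]phenol, via homoallyl borane 3 (not isolated)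
Conditions: 2 (1.5 equiv), 9-BBN-H (9-borabicyclo[3.3.1]nonane, 1.2 equiv), THF, 0 → 25 °C; then 1, Pd(OAc)2 (2 mol %), SPhos (2-dicyclohexylphosphino-2′,6′-dimethoxybiphenyl, 4 mol %), K3PO4 (3 equiv), THF/H2O, 60 °C
Reagents that add atoms: none
Why: 9-BBN hydroborates only the terminal, monosubstituted double bond of the diene with boron at C1, and the primary alkylborane undergoes B-alkyl Suzuki–Miyaura coupling with the aryl bromide (the free phenol is tolerated as its phenoxide); no stereocentre is formed and the E double bond is carried over unchanged.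

Step 2
Reactants: 4 4-methyl-3-[(3E)-pent-3-en-1-yl]phenol
Product: 6 rac-(1R,2R,8aR)-1,8a-dimethyl-6-oxo-1,2,3,4,6,8a-hexahydronaphthalen-2-yl acetate, via aryloxy-λ3-iodane 5 (not isolated)
Conditions: PhI(OAc)2 (1.1 equiv), AcOH/(CF3)2CHOH 1:1, 0.02 M, −10 °C
Reagents that add atoms: (diacetoxyiodo)benzene CC(=O)OI(OC(C)=O)c1ccccc1; acetic acid CC(=O)O
Why: Proposed new method: ligand exchange at trivalent iodine gives aryloxy-λ3-iodane 5, whose ionisation in the fluoroalcohol turns the methyl-bearing para carbon of the phenol, normally a nucleophilic site, into an electrophile (phenoxonium ion, a vinylogous enolonium); the tethered E olefin, the second nucleophilic carbon, adds to it through a chair-like 6-endo transition state while acetate captures the developing secondary cation from the opposite face (anti addition), which places OAc and the C1 methyl trans-diequatorial and the C1 methyl cis to the new axial C8a methyl, so all three stereocentres are set relative to each other, in racemic form; the closest known reactions are hypervalent-iodine oxidative dearomatisations of para-alkylphenols terminated by π-nucleophiles (oxidative Prins and oxidative polyene cyclisations) and Johnson-type cation–olefin cyclisations in carboxylic acids.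

Step 3
Reactants: 6 rac-(1R,2R,8aR)-1,8a-dimethyl-6-oxo-1,2,3,4,6,8a-hexahydronaphthalen-2-yl acetate
Product: 7 (4aR,5R,6R)-6-hydroxy-4a,5-dimethyl-5,6,7,8-tetrahydronaphthalen-2(4aH)-one
Conditions: immobilised Candida antarctica lipase B (Novozym 435), phosphate buffer pH 7.2/t-BuOMe, 30 °C, stopped at 50 % conversion; chromatography
Reagents that add atoms: none
Why: Lipase-catalysed kinetic resolution by enantioselective ester hydrolysis: by the Kazlauskas rule the enzyme cleaves the acetate whose carbinol carbon is R (large substituent = the CH(CH3)–C(quaternary) side, medium = ring CH2), and because step 2 fixed the relative configuration this gives the (4aR,5R,6R) alcohol (at most 50 %), the (1S,2S,8aS) acetate staying behind.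

Step 4
Reactants: 7 (4aR,5R,6R)-6-hydroxy-4a,5-dimethyl-5,6,7,8-tetrahydronaphthalen-2(4aH)-one; 8 acetone
Product: 10 (4aR,5R,6R)-6-hydroxy-3-(2-hydroxypropan-2-yl)-4a,5-dimethyl-5,6,7,8-tetrahydronaphthalen-2(4aH)-one, via seleno-aldol adduct 9 (not isolated)
Conditions: Me2AlSeMe (3 equiv), toluene/CH2Cl2, −78 °C; 8 (6 equiv), −78 → −20 °C; then THF, pyridine, 30 % H2O2, 0 → 25 °C
Reagents that add atoms: none
Why: Aluminium selenolate Michael–aldol–elimination (a 1-acylethenyl anion equivalent, the stoichiometric surrogate of a Morita–Baylis–Hillman reaction): MeSe adds 1,4 only to the enone whose β-carbon carries hydrogen (C4), the aluminium dienolate adds to acetone at C3, and oxidation to the selenoxide followed by syn-elimination restores the C3=C4 double bond; no stereocentre of the product is formed and C4a, C5 and C6 are untouched (the free hydroxyl only consumes one equivalent of reagent).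

Step 5
Reactants: 11 prop-2-yn-1-ol
Product: 13 (2Z)-3-iodo-2-methylprop-2-en-1-ol, via vinylmagnesium alkoxide 12 (not isolated)
Conditions: MeMgBr (2.5 equiv), CuI (10 mol %), THF, −10 → 25 °C; then iodine (1.2 equiv), −60 → 0 °C
Reagents that add atoms: methylmagnesium bromide C[Mg]Br; iodine [I][I]
Why: Duboudin–Jousseaume copper-catalysed anti-carbomagnesiation of the propargylic alkoxide puts the methyl on C2 and magnesium on C3 on the same side as the CH2O–Mg group (five-membered chelate), and iodinolysis with retention therefore gives the Z vinyl iodide.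

Step 6
Reactants: 13 (2Z)-3-iodo-2-methylprop-2-en-1-ol
Product: 15 (2Z)-3-iodo-2-methylprop-2-enoic acid, via iodo-enal 14 (not isolated)
Conditions: TEMPO (2,2,6,6-tetramethylpiperidin-1-oxyl, 7 mol %), NaOCl (2 mol %), NaClO2 (2 equiv), MeCN/sodium phosphate buffer pH 6.7, 35 °C
Reagents that add atoms: sodium chlorite [Na+].[O-]Cl=O
Why: TEMPO-catalysed oxidation with chlorite as terminal oxidant takes the primary allylic alcohol through aldehyde 14 to the acid without touching the vinyl iodide or its Z geometry.

Step 7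
Reactants: 15 (2Z)-3-iodo-2-methylprop-2-enoic acid
Product: 16 (2Z)-2-methyl-3-(methylsulfanyl)prop-2-enoic acid
Conditions: NaSMe (2.5 equiv), CuI (10 mol %), DMF, 25 → 50 °C; then aq. HCl to pH 2
Reagents that add atoms: sodium methanethiolate [Na+].[S-]C
Why: Copper-catalysed Ullmann-type vinylic C–S coupling, accelerated by the cis carboxylate (Hurtley-type), replaces iodide by methanethiolate with retention of the double-bond geometry, and the product carboxylate is too poor a Michael acceptor for thiolate-mediated Z to E equilibration.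

Step 8
Reactants: 10 (4aR,5R,6R)-6-hydroxy-3-(2-hydroxypropan-2-yl)-4a,5-dimethyl-5,6,7,8-tetrahydronaphthalen-2(4aH)-one; 16 (2Z)-2-methyl-3-(methylsulfanyl)prop-2-enoic acid
Product: 18 (1R,2R,8aR)-7-(2-hydroxypropan-2-yl)-1,8a-dimethyl-6-oxo-1,2,3,4,6,8a-hexahydronaphthalen-2-yl (2Z)-2-methyl-3-(methylsulfanyl)prop-2-enoate, via mixed anhydride 17 (not isolated)
Conditions: 16, 2,4,6-trichlorobenzoyl chloride, Et3N, toluene, 25 °C; then 10, DMAP (4-(dimethylamino)pyridine), toluene, 25 → 40 °C
Reagents that add atoms: none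
Why: Yamaguchi esterification: DMAP transfers the less hindered thioacryloyl group of mixed anhydride 17 to the secondary hydroxyl (the tertiary carbinol is not acylated), the C–O bond of the alcohol is not broken so the carbinol keeps its configuration, and the Z olefin is unaffected under these mild conditions.

## Compound list

1 | 3-bromo-4-methylphenol | Cc1ccc(O)cc1Br | starting material
2 | (3E)-penta-1,3-diene | C=C/C=C/C | starting material
3 | 9-[(3E)-pent-3-en-1-yl]-9-borabicyclo[3.3.1]nonane | C/C=C/CCB1C2CCCC1CCC2 | intermediate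
4 | 4-methyl-3-[(3E)-pent-3-en-1-yl]phenol | C/C=C/CCc1cc(O)ccc1C | intermediate
5 | {4-methyl-3-[(3E)-pent-3-en-1-yl]phenoxy}(phenyl)-λ3-iodanyl acetate | C/C=C/CCc1cc(OI(OC(C)=O)c2ccccc2)ccc1C | intermediate
6 | rac-(1R,2R,8aR)-1,8a-dimethyl-6-oxo-1,2,3,4,6,8a-hexahydronaphthalen-2-yl acetate (racemate) | CC(=O)O[C@@H]1CCC2=CC(=O)C=C[C@]2(C)[C@H]1C | intermediate
7 | (4aR,5R,6R)-6-hydroxy-4a,5-dimethyl-5,6,7,8-tetrahydronaphthalen-2(4aH)-one | O[C@@H]1CCC2=CC(=O)C=C[C@]2(C)[C@H]1C | intermediate
8 | acetone (propan-2-one) | CC(C)=O | starting material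
9 | (4aR,5R,6R)-6-hydroxy-3-(2-hydroxypropan-2-yl)-4a,5-dimethyl-4-(methylselanyl)-4,4a,5,6,7,8-hexahydronaphthalen-2(3H)-one (mixture of C3/C4 epimers) | O[C@@H]1CCC2=CC(=O)C(C(C)(C)O)C([Se]C)[C@]2(C)[C@H]1C | intermediate
10 | (4aR,5R,6R)-6-hydroxy-3-(2-hydroxypropan-2-yl)-4a,5-dimethyl-5,6,7,8-tetrahydronaphthalen-2(4aH)-one | O[C@@H]1CCC2=CC(=O)C(C(C)(C)O)=C[C@]2(C)[C@H]1C | intermediate
11 | prop-2-yn-1-ol | C#CCO | starting material
12 | bromomagnesium (2Z)-3-(bromomagnesio)-2-methylprop-2-en-1-olate | Br[Mg]/C=C(/C)CO[Mg]Br | intermediate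
13 | (2Z)-3-iodo-2-methylprop-2-en-1-ol | I/C=C(/C)CO | intermediate
14 | (2Z)-3-iodo-2-methylprop-2-enal | I/C=C(/C)C=O | intermediate
15 | (2Z)-3-iodo-2-methylprop-2-enoic acid | I/C=C(/C)C(=O)O | intermediate
16 | (2Z)-2-methyl-3-(methylsulfanyl)prop-2-enoic acid | CS/C=C(/C)C(=O)O | intermediate
17 | (2Z)-2-methyl-3-(methylsulfanyl)prop-2-enoic 2,4,6-trichlorobenzoic anhydride | CS/C=C(/C)C(=O)OC(=O)c1c(Cl)cc(Cl)cc1Cl | intermediate
18 | (1R,2R,8aR)-7-(2-hydroxypropan-2-yl)-1,8a-dimethyl-6-oxo-1,2,3,4,6,8a-hexahydronaphthalen-2-yl (2Z)-2-methyl-3-(methylsulfanyl)prop-2-enoate | CS/C=C(/C)C(=O)O[C@@H]1CCC2=CC(=O)C(C(C)(C)O)=C[C@]2(C)[C@H]1C | target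

## Step count and risks

Total steps: 8 (five in the main line, three for the acid). Longest linear sequence: 5 steps (steps 1, 2, 3, 4, 8).

The three steps most likely to fail:

**Step 2, the dearomatising ring closure.** The olefin may attack the free ortho carbon next to the tether (which re-aromatises to a tetralin). The fluoroalcohol or acetate may trap the phenoxonium before the olefin does. The secondary cation may also eliminate or suffer a hydride shift instead of taking up acetate.

The fallback sets out from 4 and comes back at 7, turning the polarity around and taking the absolute configuration from a catalyst. Silylation of 4 (t-BuMe2SiCl, imidazole, DMF) gives tert-butyl(dimethyl){4-methyl-3-[(3E)-pent-3-en-1-yl]phenoxy}silane F1. Shi epoxidation gives tert-butyl(dimethyl)(4-methyl-3-{2-[(2R,3R)-3-methyloxiran-2-yl]ethyl}phenoxy)silane F2. The conditions are 1,2:4,5-di-O-isopropylidene-β-D-erythro-2,3-hexodiulo-2,6-pyranose (the D-fructose-derived ketone), Oxone (2KHSO5·KHSO4·K2SO4), K2CO3, MeCN/dimethoxymethane/aqueous buffer, 0 °C. SnCl4 in CH2Cl2 at −78 °C then lets the arene para carbon open the epoxide at its methyl-bearing carbon (6-endo, inversion, same chair as in step 2). Chloride takes the silyl group off the resulting oxocarbenium ion, and 7 is obtained directly as one enantiomer, so 6 and step 3 are bypassed. Its own weak point is again the ortho carbon, which is more competitive when the arene is the nucleophile.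

**Step 3, the enzymatic resolution.** The acetate sits next to a CH(CH3) group and a quaternary carbon, so hydrolysis may be slow or poorly selective, and the yield cannot exceed 50 %.

The fallback sets out from 4 and comes back at 7. Step 2 is run with PhI(OCOCF3)2 in (CF3)2CHOH containing (S)-2-methoxy-2-phenylacetic acid (10 equiv) in place of acetic acid, so the cation is captured by the chiral carboxylate. This gives two diastereomeric esters: (1R,2R,8aR)-1,8a-dimethyl-6-oxo-1,2,3,4,6,8a-hexahydronaphthalen-2-yl (2S)-2-methoxy-2-phenylacetate F3 and (1S,2S,8aS)-1,8a-dimethyl-6-oxo-1,2,3,4,6,8a-hexahydronaphthalen-2-yl (2S)-2-methoxy-2-phenylacetate F4. They are separated on silica or by crystallisation, and K2CO3 in MeOH cleaves F3 to 7.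

**Step 4, the selenolate Michael–aldol–elimination.** The aldol step uses a ketone as acceptor next to a crowded centre and may stall or revert.

The fallback sets out from 7 and comes back at 10, building the side chain by cross-coupling instead. Iodination (iodine, pyridine, CH2Cl2) gives (4aS,5R,6R)-6-hydroxy-3-iodo-4a,5-dimethyl-5,6,7,8-tetrahydronaphthalen-2(4aH)-one F5. Suzuki–Miyaura coupling with isopropenylboronic acid pinacol ester (Pd(dppf)Cl2, dppf = 1,1′-bis(diphenylphosphino)ferrocene, K3PO4, dioxane/H2O) gives (4aR,5R,6R)-6-hydroxy-4a,5-dimethyl-3-(prop-1-en-2-yl)-5,6,7,8-tetrahydronaphthalen-2(4aH)-one F6. Mukaiyama hydration of the 1,1-disubstituted olefin (Mn(dpm)3, dpm = 2,2,6,6-tetramethylheptane-3,5-dionate, PhSiH3, O2, i-PrOH; then P(OEt)3) gives 10.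

## Further compounds

F1 | step 2 | tert-butyl(dimethyl){4-methyl-3-[(3E)-pent-3-en-1-yl]phenoxy}silane | C/C=C/CCc1cc(O[Si](C)(C)C(C)(C)C)ccc1C
F2 | step 2 | tert-butyl(dimethyl)(4-methyl-3-{2-[(2R,3R)-3-methyloxiran-2-yl]ethyl}phenoxy)silane | C[C@H]1O[C@@H]1CCc1cc(O[Si](C)(C)C(C)(C)C)ccc1C
F3 | step 3 | (1R,2R,8aR)-1,8a-dimethyl-6-oxo-1,2,3,4,6,8a-hexahydronaphthalen-2-yl (2S)-2-methoxy-2-phenylacetate | CO[C@H](C(=O)O[C@@H]1CCC2=CC(=O)C=C[C@]2(C)[C@H]1C)c1ccccc1
F4 | step 3 | (1S,2S,8aS)-1,8a-dimethyl-6-oxo-1,2,3,4,6,8a-hexahydronaphthalen-2-yl (2S)-2-methoxy-2-phenylacetate | CO[C@H](C(=O)O[C@H]1CCC2=CC(=O)C=C[C@@]2(C)[C@@H]1C)c1ccccc1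
F5 | step 4 | (4aS,5R,6R)-6-hydroxy-3-iodo-4a,5-dimethyl-5,6,7,8-tetrahydronaphthalen-2(4aH)-one | O[C@@H]1CCC2=CC(=O)C(I)=C[C@]2(C)[C@H]1C
F6 | step 4 | (4aR,5R,6R)-6-hydroxy-4a,5-dimethyl-3-(prop-1-en-2-yl)-5,6,7,8-tetrahydronaphthalen-2(4aH)-one | O[C@@H]1CCC2=CC(=O)C(C(C)=C)=C[C@]2(C)[C@H]1C
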